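The readings stem from a simulated flask with constants of no real substance; noise was put on by code.

Divide the charges.

| flask | starting material | protic impurity | remark | time |
|---|---|---|---|---|
| midnight | 0.50 M | 0.14 M | run made earlier |  |
| spring | 0.50 M | 0.22 M | run made earlier |  |
| flask | 0.50 M | 0.100 M |  | 4.0 d |

| run | time / d | starting material / % | target / % |
|---|---|---|---|
| midnight | 0.250 | 15.2 | 4.0 |
| midnight | 0.833 | 7.4 | 0.9 |
| midnight | 1.67 | 6.0 | 1.6 |
| midnight | 2.50 | 6.6 | 1.8 |
| midnight | 3.00 | 5.8 | 2.8 |
| spring | 0.625 | 6.9 | 3.0 |
| spring | 1.25 | 7.1 | 1.6 |
| spring | 2.08 | 3.8 | 2.6 |
| spring | 2.50 | 5.7 | 1.5 |
| spring | 3.00 | 3.9 | 3.0 |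

(scatter of a reading: 1 percentage point)

* which holds at 4.0 d: what has brought the reaction to rest, or that it has not come to rest (it is still moving / forward and back rates have come level / all of the starting material has reacted)
* share of the starting material used up at 4.0 d
* target at 4.0 d, in percent of the starting material charged
* isomer of the product C at 4.0 d, in percent of the starting material charged

- the analysis behind the earlier runs scatters by 1 percentage point, standard deviation
- what has gone from starting material into another species counts as reacted, even if it can come back
- the reaction counts as stopped when no species that holds the starting material changes by six tenths of a point or more over the second half of the time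

Watch the earlier runs in slow motion. In the first instants the starting material falls hard: the midnight run reads 15.2% after 0.250 d, with target at 4.0%. By 0.833 d the midnight run reads 7.4%, and its last reading, at 3.00 d, is 5.8%, with a scatter of 1 percentage point on each. Average the last 4 readings of starting material: the midnight run reads 6.45%, the spring run 5.12%.

Now take my own reckoning. Suppose each protic impurity takes one starting material for good, so that the impurity is the limiting reagent of that loss, since it is the smaller charge. The live share is then one minus protic impurity over starting material charged, 80.0% for this flask. It is 72.0% for the midnight run and 56.0% for the spring run. Their ratio is 0.778, and the ratio of the plateaus reads 0.794, with the scatter in it.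

Scale the midnight plateau by the live share: this flask should level at 7.17% starting material, and the spring run gives 7.31%. On this estimate, 72.8% remains in this flask for target, isomer of the product C and any other species together.

The forecast says forward and back rates have come level, conversion 94%, target 2.1% and isomer of the product C 92%, on the ground that “A plateau that barely depends on impurity level looks like equilibrium”. My reckoning parts from it on isomer of the product C, where the forecast stands higher than the share my estimate leaves.

In the flask at 4.0 d, forward and back rates have come level; conversion is 93.1%, target 2.43% and isomer of the product C 60.7%.

    starting material ⇌ target (K = 0.350, k = 5.80 × 10⁻⁴ /s)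
    target ⇌ isomer of the product A (K = 1.30, k = 0.00330 /s)
    isomer of the product A ⇌ isomer of the product B (K = 1.00, k = 2.20 × 10⁻⁴ /s)
    isomer of the product B ⇌ starting material (k = 0.00600 /s)
    starting material + protic impurity → quenched substrate (k = 0.00310 /M/s)
    target ⇌ isomer of the product C (K = 25.0, k = 2.80 × 10⁻⁴ /s)
    starting material ⇌ dormant form (K = 0.520, k = 4.20 × 10⁻⁵ /s)

This flask holds 20.0% quenched substrate and 0% of its protic impurity at 4.00 d; the reckoning from the charges gave 20.0% quenched substrate. The forecast's isomer of the product C lies 31 points above the flask's. Isomer of the product C in this flask is 75.9% of the live share. Apply that to the neighbour with 0.12 M starting material: its live share is 16.7%, which gives 12.7% isomer of the product C. The neighbour holds 14.9% of it, with 80.8% quenched substrate and 3.0% of its protic impurity left, and its starting material runs out first, at 1.5%.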